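The green run, with 1 equiv of free base, keeps 45.4% of its electrophile at 3.00 h, and the violet run, with 1.5 equiv, keeps 45.2%. I therefore read one clock from the green run for the flasks below.

all flasks: gas 9.2 mM (held)

| flask | electrophile | free base | remark | time |
|---|---|---|---|---|
| grey | 20 mM | 2 equiv | run made earlier |  |
| green | 20 mM | 1 equiv | run made earlier |  |
| violet | 20 mM | 1.5 equiv | run made earlier |  |
| amber | 10 mM | 2 equiv | run made earlier |  |
| birch | 20 mM | 2.00 equiv | everything together at the start | 2.5 h |
| ash | 20 mM (fed, over 30 min) | 2.00 equiv | all else is in the flask from the start; the feed brings no volume worth counting | 2.5 h |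
| maple | 20 mM | 2.00 equiv (in portions, 2, over 30 min) | first portion at the start, last at 30 min | 2.5 h |
| larch | 20 mM | 2.00 equiv (fed, over 30 min) | all else is in the flask from the start; the feed brings no volume worth counting | 2.5 h |

- grey (time / min: target / %, electrophile / %): 25.0: 3.9, 92.4; 50.0: 14.8, 84.7; 60.0: 15.9, 80.0; 90.0: 24.8, 70.8
- green (time / h: target / %, electrophile / %): 0.833: 14.3, 83.2; 1.50: 23.6, 69.0; 2.50: 32.8, 51.7; 3.00: 34.8, 45.4
- violet (time / h: target / %, electrophile / %): 0.250: 2.1, 95.6; 0.500: 6.5, 91.6; 1.33: 22.8, 73.5; 3.00: 35.5, 45.2
- amber (time / h: target / %, electrophile / %): 0.417: 6.9, 91.7; 1.00: 19.1, 77.1; 2.00: 33.0, 55.2; 3.00: 36.1, 39.4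

(readings scatter by 1 percentage point)

- at the start none of nucleophile is dissolved
- the earlier runs were read with a standard deviation of 1 percentage point
- steps thought possible: electrophile + nucleophile <-> acid set free + target; nucleophile + acid set free <-> protonated nucleophile; gas <-> nucleophile; nucleophile + target -> over-reaction product; acid set free + free base <-> salt of the base

* which flask leads in amount of target, in percent of the electrophile charged ("all alike" within 1.5 percentage points) (birch / ash / maple / larch / all alike)
* how much target is there at the end, in percent of the electrophile charged: birch
* how much target is there at the end, in percent of the electrophile charged: ash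
* how much target is there at the end, in percent of the electrophile charged: maple
* how much target is there at the end, in percent of the electrophile charged: larch

Between its first and last readings, the green run's logarithm of electrophile falls at k = 0.280 h⁻¹. Drawn back to the full charge, that line starts at a lag L = 0.175 h. At 2.5 h the clock shows 0.650: this is the turnover count τ, k times the time past the lag.

At the end of the green run, target over electrophile reads 0.767, and minus the logarithm of electrophile reads 0.790. I take the selectivity factor as near one, which makes electrophile e^(−τ) and target τe^(−τ) of the charge.

The target curve lies flat through L, then climbs at about 0.280 h⁻¹ of the charge. It bends over and crosses electrophile where τ reaches one, at 3.75 h. That crossing is also its crest, 36.8%, and beyond it the curve runs towards zero. Birch stops before the crest, at 33.9%, where a unit of τ is worth just 0.183 of the charge.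

Maple's first portion, 1.00, matches the green charge. Larch's free base enters at 4.00 h⁻¹, counted on the electrophile charge, faster than the turnover. So I give both the birch count.

The part of ash's electrophile fed after the lag misses some of the count, on average over the whole charge 0.0295, which gives 33.4%. That gap of 0.50 percentage points stays inside the margin, so I say all alike.

The forecast says all alike, with 32.6% for birch, 32.1% for ash, 32.6% for maple and 32.6% for larch, lower than my figures, on the ground that “any base that stays ahead of the acid suffices”.

The flasks give all alike: birch 33.3%, ash 32.8%, maple 33.3%, larch 33.3%.

    electrophile + nucleophile ⇌ acid set free + target (K = 1.96, k = 45.7 L mol⁻¹ h⁻¹)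
    nucleophile + acid set free ⇌ protonated nucleophile, settled at all times (K = 69500 L mol⁻¹)
    gas ⇌ nucleophile, rate k3*(csat - [nucleophile]) (kL = 3.12 h⁻¹)
    nucleophile + target → over-reaction product (k = 47.5 L mol⁻¹ h⁻¹)
    acid set free + free base ⇌ salt of the base (K = 46.5 L mol⁻¹, k = 99.0 L mol⁻¹ h⁻¹)

The two turnings of nucleophile have close constants, 47.5 L mol⁻¹ h⁻¹ towards over-reaction product and 45.7 L mol⁻¹ h⁻¹ towards target, a selectivity factor of 1.04. Target over electrophile in birch at 2.50 h stands at 0.631 against my count of 0.650, and in ash at 6.0 h, with target 29.5% and electrophile 17.6%, it stands at 1.68 against a count of 1.60.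

(Readings and results are simulated from invented constants; scatter was added.)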